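**Strategy.** With the octahydronaphthalene numbered so that C1 carries the dienoic acid and C7 the sulfate, ring B (C4a, C5, C6, C7, C8, C8a) is disconnected at C4a–C5 and C8–C8a. C5–C6–C7(O)–C8 becomes a 2-silyloxy diene, and the fusion bond C4a–C8a the α,β-bond of a cyclohexenone that already holds C1 and C2. One endo Diels–Alder reaction closes ring B, sets C4a, C8a and C8 and puts oxygen on C7. The diene is 4-silyloxy-2H-thiopyran: its CH2–S bridge is a temporary ring that becomes the C8 methyl cis to the fusion hydrogens, which an (E)-diene would not give. The C4 carbonyl later becomes the C3=C4 alkene.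

Key step: step 7

Assumption: the absolute sense of induction of the cationic oxazaborolidine in step 3 is taken as that of the (R)-catalyst written; were it opposite, the (S)-catalyst would be used and nothing else would change.

Step 1
Reactants: 1 (E)-2-methylbut-2-enal; 2 3-(triphenyl-λ5-phosphanylidene)butan-2-one
Product: 3 (3E,5E)-3,5-dimethylhepta-3,5-dien-2-one
Conditions: toluene, 100 °C
Reagents that add atoms: none
Why: Wittig reaction of the acyl-stabilised ylide with the α-branched enal should give the (E)-trisubstituted enone (carbonyl trans to the butenyl group), and the (E)-alkene of the aldehyde is carried over unchanged.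

Step 2
Reactants: 3 (3E,5E)-3,5-dimethylhepta-3,5-dien-2-one
Product: 4 triisopropylsilyl dienol ether (2-silyloxy triene)
Conditions: i-Pr3SiOTf, Et3N, CH2Cl2, 0 °C
Reagents that add atoms: triisopropylsilyl trifluoromethanesulfonate, CC(C)[Si](C(C)C)(C(C)C)OS(=O)(=O)C(F)(F)F
Why: Soft enolisation (silyl enol ether formation) at the methyl ketone α-carbon, preferred over the vinylogous methyl groups, gives the cross-conjugated 2-silyloxy triene, whose CH2=C(OSi)–C(CH3)=CH terminus is a reactive s-cis diene.

Step 3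
Reactants: 4 2-silyloxy triene; 5 2,2,2-trifluoroethyl prop-2-enoate
Product: 7 ring-A keto ester (both epimers at the methyl-bearing carbon), via silyl enol ether 6 (not isolated)
Conditions: (R)-3,3-diphenyl-1-(2-methylphenyl)tetrahydro-1H,3H-pyrrolo[1,2-c][1,3,2]oxazaborole·HN(SO2CF3)2 (20 mol %), CH2Cl2, −78 → −40 °C; then aq. HF, MeCN, 0 °C
Reagents that add atoms: none
Why: Enantioselective Diels–Alder reaction in which the 2-silyloxy group (para rule) and the 1-alkenyl group (ortho rule) both direct the ester carbon to the butenyl-bearing terminus, the endo transition state places the ester cis to the outside (E) butenyl group, the chiral boron Lewis acid fixes the absolute configuration, and fluoride work-up unmasks the ketone.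

Step 4
Reactants: 7 ring-A keto ester
Product: 9 cyclohexenone dienophile, via trimethylsilyl enol ether 8 (not isolated)
Conditions: LiN(iPr)2, Me3SiCl, THF, −78 °C; then Pd(OAc)2, MeCN, 25 °C
Reagents that add atoms: none
Why: Saegusa–Ito oxidation, in which kinetic deprotonation by the hindered amide occurs at the CH2 rather than the CH(CH3) α-carbon (and faster than at the ester α-carbon) and divalent palladium dehydrogenates the derived silyl enol ether to the enone without touching the two stereocentres.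

Step 5
Reactants: 10 tetrahydro-4H-thiopyran-4-one
Product: 12 2,3-dihydro-4H-thiopyran-4-one, via α-chloro sulfide 11 (not isolated)
Conditions: N-chlorosuccinimide, pyridine, CH2Cl2, 0 → 25 °C
Reagents that add atoms: none
Why: Pummerer-type α-chlorination of the sulfide followed by base-induced loss of HCl toward the ketone α-carbon gives the vinylogous thioester.

Step 6
Reactants: 12 2,3-dihydro-4H-thiopyran-4-one
Product: 13 4-(tert-butyldimethylsilyloxy)-2H-thiopyran
Conditions: t-BuMe2SiOTf, Et3N, CH2Cl2, 0 °C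
Reagents that add atoms: tert-butyldimethylsilyl trifluoromethanesulfonate, CC(C)(C)[Si](C)(C)OS(=O)(=O)C(F)(F)F
Why: Soft enolisation (silyl enol ether formation) toward the only enolisable α-CH2 gives the cyclic, s-cis-locked 2-silyloxy-1-thio diene.

Step 7
Reactants: 9 cyclohexenone dienophile; 13 4-(tert-butyldimethylsilyloxy)-2H-thiopyran
Product: 14 endo cycloadduct (thia-bridged tricycle)
Conditions: Me2AlCl (30 mol %), CH2Cl2, −78 → −30 °C
Reagents that add atoms: none
Why: The Lewis-acid-bound enone 9 and the electron-rich cyclic diene 13 combine in a concerted, asynchronous normal-demand [4+2] cycloaddition (Diels–Alder reaction; closest known type: additions of 2-silyloxy dienes and of 2H-thiopyrans, used as cis-diene equivalents, to cyclohexenones). Ring B closes as the six-membered ring of this intermolecular [4+2] addition, the bonds C4a–C5 and C8–C8a forming suprafacially on both partners, and the thia bridge makes the adduct a 2-thiabicyclo[2.2.2]octene that is only a temporary ring. C4a and C8a become cis because both bonds form on one face of the ring alkene, and that face is the one anti to the C1 ester and the C2 butenyl group, which sit cis on the other face. C8 is set by the endo rule: with ring A under the diene, the CH2–S bridge ends up on the side of the ring-fusion hydrogens, so that after sulfur removal the C8 methyl is cis to them. Regiochemistry follows from the diene polarisation (the silyloxy group and the ring sulfur both make the CH2-bearing terminus nucleophilic), so this terminus bonds to the enone β-carbon C8a. The step needs facial, endo and regio-selectivity, secured respectively by the C1/C2 substituents, by secondary orbital overlap under Lewis acid catalysis and by the donor pattern of the diene.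

Step 8
Reactants: 14 endo cycloadduct
Product: 16 alkenyl triflate, via lithium enolate 15 (not isolated)
Conditions: LiN(iPr)2, THF, −78 °C; then N-(5-chloropyridin-2-yl)bis(trifluoromethanesulfonimide), −78 → −20 °C
Reagents that add atoms: N-(5-chloropyridin-2-yl)bis(trifluoromethanesulfonimide), O=S(=O)(N(c1ccc(Cl)cn1)S(=O)(=O)C(F)(F)F)C(F)(F)F
Why: Kinetic enolate formation is expected at C3–H on the periphery of ring A, because the other α-hydrogen (at ring-fusion carbon C4a) is shielded by the C–S bond of the thia bridge, and O-triflation of the enolate fixes the C3=C4 position while erasing the unneeded stereocentre at C3.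

Step 9
Reactants: 16 alkenyl triflate
Product: 17 thia-bridged tricyclic diene (C3=C4 alkene in place)
Conditions: Pd(OAc)2 (10 mol %), PPh3, HCO2H, n-Bu3N, DMF, 60 °C
Reagents that add atoms: none
Why: Palladium-catalysed formate reduction of the alkenyl triflate (oxidative addition to zerovalent palladium, formate exchange, decarboxylation, reductive elimination) replaces the triflate by hydrogen without moving the double bond.

Step 10
Reactants: 17 thia-bridged tricyclic diene
Product: 18 cis-fused hexahydronaphthalene silyl enol ether ester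
Conditions: sponge Ni (W-2 grade, deactivated in refluxing acetone), THF/acetone, 25 °C
Reagents that add atoms: none
Why: Reductive desulfurisation (hydrogenolysis of both C–S bonds on the hydrogen-loaded nickel) turns the bridge CH2 into the C8 methyl and C5 into CH2 without touching a stereocentre, and the deactivated catalyst is expected to spare the two trisubstituted alkenes and the silyl enol ether.

Step 11
Reactants: 18 silyl enol ether ester; 19 triethyl (2E)-4-phosphonobut-2-enoate
Product: 21 (2E,4E)-dienoate silyl enol ether, via aldehyde 20 (not isolated)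
Conditions: iBu2AlH, CH2Cl2, −78 °C; then 19/LiN(SiMe3)2, THF, −78 → 0 °C
Reagents that add atoms: none
Why: Half-reduction of the activated ester gives the aldehyde, which is trapped in the same flask by Horner–Wadsworth–Emmons reaction with the lithiated γ-phosphonocrotonate to give the (2E,4E)-dienoate, the low temperature preserving the C1 stereocentre.

Step 12
Reactants: 21 dienoate silyl enol ether
Product: 22 C7 ketone
Conditions: HF·pyridine, pyridine, THF, 0 °C
Reagents that add atoms: none
Why: Buffered fluoride cleavage of the silyl enol ether protonates C6 and releases the ketone without enolising toward C8, so the kinetically set C8 configuration is kept.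

Step 13
Reactants: 22 C7 ketone
Product: 23 (7S)-alcohol
Conditions: LiBH(s-Bu)3, THF, −78 °C
Reagents that add atoms: none
Why: Hydride reduction in which the bulky borohydride should attack the ketone face opposite the adjacent C8 methyl (equatorial attack on the conformer with equatorial methyl), giving the axial 7-alcohol cis to the methyl, faster than it reduces the dienoate.

Step 14
Reactants: 23 (7S)-alcohol
Product: 24 sulfate monoester ethyl ester
Conditions: SO3·pyridine, pyridine, 40 °C
Reagents that add atoms: sulfur trioxide–pyridine complex, [O-]S(=O)(=O)[n+]1ccccc1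
Why: O-Sulfation of the secondary alcohol by the sulfur trioxide–amine complex proceeds with retention at C7 and leaves ester and alkenes untouched.

Step 15
Reactants: 24 sulfate monoester ethyl ester
Product: 25 CNP0450810.2
Conditions: LiOH, THF/H2O, 25 °C; then aq. HCl
Reagents that add atoms: lithium hydroxide, [Li+].[OH-]
Why: Saponification of the ethyl ester by hydroxide (acyl–oxygen cleavage) leaves the alkyl sulfate monoester, which resists aqueous base, and acidification gives the target.

**Compound list**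

1 | (E)-2-methylbut-2-enal | C/C=C(\C)C=O | starting material
2 | 3-(triphenyl-λ5-phosphanylidene)butan-2-one | CC(=O)C(C)=P(c1ccccc1)(c1ccccc1)c1ccccc1 | starting material
3 | (3E,5E)-3,5-dimethylhepta-3,5-dien-2-one | C/C=C(\C)/C=C(\C)C(C)=O | intermediate
4 | triisopropyl{[(3E,5E)-3,5-dimethylhepta-1,3,5-trien-2-yl]oxy}silane | C/C=C(\C)/C=C(\C)C(=C)O[Si](C(C)C)(C(C)C)C(C)C | intermediate
5 | 2,2,2-trifluoroethyl prop-2-enoate | C=CC(=O)OCC(F)(F)F | starting material
6 | 2,2,2-trifluoroethyl (1S,2R)-2-[(2E)-but-2-en-2-yl]-3-methyl-4-[(triisopropylsilyl)oxy]cyclohex-3-ene-1-carboxylate | C/C=C(\C)[C@@H]1C(C)=C(O[Si](C(C)C)(C(C)C)C(C)C)CC[C@@H]1C(=O)OCC(F)(F)F | intermediate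
7 | 2,2,2-trifluoroethyl (1S,2R)-2-[(2E)-but-2-en-2-yl]-3-methyl-4-oxocyclohexane-1-carboxylate (both C3 epimers) | C/C=C(\C)[C@@H]1C(C)C(=O)CC[C@@H]1C(=O)OCC(F)(F)F | intermediate
8 | 2,2,2-trifluoroethyl (1S,6R)-6-[(2E)-but-2-en-2-yl]-5-methyl-4-[(trimethylsilyl)oxy]cyclohex-3-ene-1-carboxylate (both C5 epimers) | C/C=C(\C)[C@@H]1C(C)C(O[Si](C)(C)C)=CC[C@@H]1C(=O)OCC(F)(F)F | intermediate
9 | 2,2,2-trifluoroethyl (1S,6R)-6-[(2E)-but-2-en-2-yl]-5-methyl-4-oxocyclohex-2-ene-1-carboxylate (both C5 epimers) | C/C=C(\C)[C@@H]1C(C)C(=O)C=C[C@@H]1C(=O)OCC(F)(F)F | intermediate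
10 | tetrahydro-4H-thiopyran-4-one | O=C1CCSCC1 | starting material
11 | 2-chlorotetrahydro-4H-thiopyran-4-one | O=C1CCSC(Cl)C1 | intermediate
12 | 2,3-dihydro-4H-thiopyran-4-one | O=C1C=CSCC1 | intermediate
13 | tert-butyldimethyl(2H-thiopyran-4-yloxy)silane | CC(C)(C)[Si](C)(C)OC1=CCSC=C1 | intermediate
14 | 2,2,2-trifluoroethyl 4-[(2E)-but-2-en-2-yl]-11-[(tert-butyldimethylsilyl)oxy]-5-methyl-6-oxo-9-thiatricyclo[6.2.2.0(2,7)]dodec-11-ene-3-carboxylate; cyclohexanone ring cis-fused and endo (anti to the CH2–S bridge), ester and butenyl cis to each other and anti to the bicyclic cage, C5 as epimers | C/C=C(\C)[C@@H]1C(C)C(=O)[C@H]2[C@H]3C=C(O[Si](C)(C)C(C)(C)C)[C@H](CS3)[C@H]2[C@@H]1C(=O)OCC(F)(F)F | intermediate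
15 | lithium C5=C6 enolate of 14 | [Li+].C/C=C(\C)[C@@H]1C(C)=C([O-])[C@H]2[C@H]3C=C(O[Si](C)(C)C(C)(C)C)[C@H](CS3)[C@H]2[C@@H]1C(=O)OCC(F)(F)F | intermediate
16 | 2,2,2-trifluoroethyl 4-[(2E)-but-2-en-2-yl]-11-[(tert-butyldimethylsilyl)oxy]-5-methyl-6-{[(trifluoromethyl)sulfonyl]oxy}-9-thiatricyclo[6.2.2.0(2,7)]dodeca-5,11-diene-3-carboxylate (stereochemistry as in 14) | C/C=C(\C)[C@@H]1C(C)=C(OS(=O)(=O)C(F)(F)F)[C@H]2[C@H]3C=C(O[Si](C)(C)C(C)(C)C)[C@H](CS3)[C@H]2[C@@H]1C(=O)OCC(F)(F)F | intermediate
17 | 2,2,2-trifluoroethyl 4-[(2E)-but-2-en-2-yl]-11-[(tert-butyldimethylsilyl)oxy]-5-methyl-9-thiatricyclo[6.2.2.0(2,7)]dodeca-5,11-diene-3-carboxylate (stereochemistry as in 14) | C/C=C(\C)[C@@H]1C(C)=C[C@H]2[C@H]3C=C(O[Si](C)(C)C(C)(C)C)[C@H](CS3)[C@H]2[C@@H]1C(=O)OCC(F)(F)F | intermediate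
18 | 2,2,2-trifluoroethyl (1S,2R,4aS,8R,8aS)-2-[(2E)-but-2-en-2-yl]-7-[(tert-butyldimethylsilyl)oxy]-3,8-dimethyl-1,2,4a,5,8,8a-hexahydronaphthalene-1-carboxylate | C/C=C(\C)[C@@H]1C(C)=C[C@H]2CC=C(O[Si](C)(C)C(C)(C)C)[C@H](C)[C@H]2[C@@H]1C(=O)OCC(F)(F)F | intermediate
19 | ethyl (2E)-4-(diethoxyphosphoryl)but-2-enoate (triethyl 4-phosphonocrotonate) | CCOC(=O)/C=C/CP(=O)(OCC)OCC | starting material
20 | (1S,2R,4aS,8R,8aS)-2-[(2E)-but-2-en-2-yl]-7-[(tert-butyldimethylsilyl)oxy]-3,8-dimethyl-1,2,4a,5,8,8a-hexahydronaphthalene-1-carbaldehyde | C/C=C(\C)[C@@H]1C(C)=C[C@H]2CC=C(O[Si](C)(C)C(C)(C)C)[C@H](C)[C@H]2[C@@H]1C=O | intermediate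
21 | ethyl (2E,4E)-5-[(1S,2R,4aS,8R,8aR)-2-[(2E)-but-2-en-2-yl]-7-[(tert-butyldimethylsilyl)oxy]-3,8-dimethyl-1,2,4a,5,8,8a-hexahydronaphthalen-1-yl]penta-2,4-dienoate | C/C=C(\C)[C@@H]1C(C)=C[C@H]2CC=C(O[Si](C)(C)C(C)(C)C)[C@H](C)[C@H]2[C@@H]1/C=C/C=C/C(=O)OCC | intermediate
22 | ethyl (2E,4E)-5-[(1S,2R,4aS,8R,8aR)-2-[(2E)-but-2-en-2-yl]-3,8-dimethyl-7-oxo-1,2,4a,5,6,7,8,8a-octahydronaphthalen-1-yl]penta-2,4-dienoate | C/C=C(\C)[C@@H]1C(C)=C[C@H]2CCC(=O)[C@H](C)[C@H]2[C@@H]1/C=C/C=C/C(=O)OCC | intermediate
23 | ethyl (2E,4E)-5-[(1S,2R,4aS,7S,8R,8aR)-2-[(2E)-but-2-en-2-yl]-7-hydroxy-3,8-dimethyl-1,2,4a,5,6,7,8,8a-octahydronaphthalen-1-yl]penta-2,4-dienoate | C/C=C(\C)[C@@H]1C(C)=C[C@H]2CC[C@H](O)[C@H](C)[C@H]2[C@@H]1/C=C/C=C/C(=O)OCC | intermediate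
24 | ethyl (2E,4E)-5-[(1S,2R,4aS,7S,8R,8aR)-2-[(2E)-but-2-en-2-yl]-3,8-dimethyl-7-(sulfooxy)-1,2,4a,5,6,7,8,8a-octahydronaphthalen-1-yl]penta-2,4-dienoate | C/C=C(\C)[C@@H]1C(C)=C[C@H]2CC[C@H](OS(=O)(=O)O)[C@H](C)[C@H]2[C@@H]1/C=C/C=C/C(=O)OCC | intermediate
25 | (2E,4E)-5-[(1S,2R,4aS,7S,8R,8aR)-2-[(2E)-but-2-en-2-yl]-3,8-dimethyl-7-(sulfooxy)-1,2,4a,5,6,7,8,8a-octahydronaphthalen-1-yl]penta-2,4-dienoic acid (CNP0450810.2) | C/C=C(\C)[C@@H]1C(C)=C[C@H]2CC[C@H](OS(=O)(=O)O)[C@H](C)[C@H]2[C@@H]1/C=C/C=C/C(=O)O | target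

**Step count.** 15 steps in total; the longest linear sequence is 13 steps (steps 1–4 and 7–15), and the diene branch (steps 5–6) is 2 steps.

**Steps most likely to fail**

Step 7. The Lewis acid may be sequestered by the sulfide and silyl ether donors so that the cycloaddition stalls, or the endo and facial preferences may erode at the higher temperature then needed. The fallback builds the same two bonds stepwise by an anionic double Michael addition. It sets out from 9 and from ketone 12: deprotonation of 12 at its CH2 next to the carbonyl with LiN(iPr)2 gives the lithium dienolate (F1). Conjugate addition of F1 to 9 anti to the ester-bearing carbon gives the lithium enolate of the Michael adduct (F2). On warming, F2 closes onto the carbon next to sulfur of the vinylogous thioester to give the bicyclic lithium enolate (F3). Trapping of F3 with t-BuMe2SiOTf returns to the route at 14.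

Step 8. Deprotonation may compete at the ring-fusion carbon (which would also open the thia bridge by β-elimination of thiolate) or at the ester α-carbon, giving the regioisomeric triflate or epimerisation at C1. The fallback fixes the alkene position with a sulfone before the cycloaddition and forms the alkene by Julia olefination, with no strong base after the cycloaddition. It sets out from 9: kinetic α′-deprotonation with LiN(iPr)2 at the CH(CH3) carbon gives the cross-conjugated lithium dienolate (F4). Sulfenylation of F4 with PhSSPh gives the phenylsulfanyl enone (F5). Oxidation of F5 with KHSO5 gives the quaternary β-keto sulfone (F6). Cycloaddition of F6 with 13 under Me2AlCl catalysis gives the sulfonyl cycloadduct (F7). Reduction of the ketone of F7 with LiAlH(Ot-Bu)3 gives the β-hydroxy sulfone (F8). Acetylation of F8 with Ac2O and 4-(dimethylamino)pyridine gives the β-acetoxy sulfone (F9). Reductive elimination of F9 with SmI2/HMPA returns to the route at 17.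

Step 3. Enantio- or endo-selectivity may be insufficient with this trisubstituted silyloxy triene, or Mukaiyama–Michael addition may take the place of cycloaddition. The fallback uses a covalently bound oxazolidinone auxiliary. It sets out from 4: cycloaddition with (R)-3-acryloyl-4-benzyloxazolidin-2-one promoted by Et2AlCl (chelated s-cis acrylimide, diene adding to the face away from the benzyl group) gives the silyl enol ether imide (F10). Fluoride work-up of F10 gives the keto imide (F11). Transesterification of F11 with LiOCH2CF3 returns to the route at 7.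

Further compounds
F1 | step 7 | lithium 2H-thiopyran-4-olate (dienolate of 12) | [Li+].[O-]C1=CCSC=C1
F2 | step 7 | lithium enolate of the Michael adduct of F1 and 9 (4-oxo-3,4-dihydro-2H-thiopyran-3-yl group on the former enone β-carbon) | [Li+].C/C=C(\C)[C@@H]1C(C)C([O-])=C[C@@H]([C@H]2CSC=CC2=O)[C@@H]1C(=O)OCC(F)(F)F
F3 | step 7 | lithium C11 enolate of the 6,11-dioxo-9-thiatricyclo[6.2.2.0(2,7)]dodecane ester (desilyl 14) | [Li+].C/C=C(\C)[C@@H]1C(C)C(=O)[C@H]2[C@H]3C=C([O-])[C@H](CS3)[C@H]2[C@@H]1C(=O)OCC(F)(F)F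
F4 | step 8 | cross-conjugated lithium dienolate of 9 (enolate toward the methyl-bearing carbon) | [Li+].C/C=C(\C)[C@@H]1C(C)=C([O-])C=C[C@@H]1C(=O)OCC(F)(F)F
F5 | step 8 | 2,2,2-trifluoroethyl (1S,6R)-6-[(2E)-but-2-en-2-yl]-5-methyl-4-oxo-5-(phenylsulfanyl)cyclohex-2-ene-1-carboxylate | C/C=C(\C)[C@@H]1C(C)(Sc2ccccc2)C(=O)C=C[C@@H]1C(=O)OCC(F)(F)F
F6 | step 8 | 2,2,2-trifluoroethyl (1S,6R)-6-[(2E)-but-2-en-2-yl]-5-methyl-4-oxo-5-(phenylsulfonyl)cyclohex-2-ene-1-carboxylate | C/C=C(\C)[C@@H]1C(C)(S(=O)(=O)c2ccccc2)C(=O)C=C[C@@H]1C(=O)OCC(F)(F)F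
F7 | step 8 | 5-(phenylsulfonyl) analogue of cycloadduct 14 | C/C=C(\C)[C@@H]1C(C)(S(=O)(=O)c4ccccc4)C(=O)[C@H]2[C@H]3C=C(O[Si](C)(C)C(C)(C)C)[C@H](CS3)[C@H]2[C@@H]1C(=O)OCC(F)(F)F
F8 | step 8 | 6-hydroxy-5-(phenylsulfonyl) derivative obtained from F7 | C/C=C(\C)[C@@H]1C(C)(S(=O)(=O)c4ccccc4)C(O)[C@H]2[C@H]3C=C(O[Si](C)(C)C(C)(C)C)[C@H](CS3)[C@H]2[C@@H]1C(=O)OCC(F)(F)F
F9 | step 8 | 6-acetoxy-5-(phenylsulfonyl) derivative obtained from F8 | C/C=C(\C)[C@@H]1C(C)(S(=O)(=O)c4ccccc4)C(OC(C)=O)[C@H]2[C@H]3C=C(O[Si](C)(C)C(C)(C)C)[C@H](CS3)[C@H]2[C@@H]1C(=O)OCC(F)(F)F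
F10 | step 3 | (R)-4-benzyl-3-{(1S,2R)-2-[(2E)-but-2-en-2-yl]-3-methyl-4-[(triisopropylsilyl)oxy]cyclohex-3-ene-1-carbonyl}oxazolidin-2-one | C/C=C(\C)[C@@H]1C(C)=C(O[Si](C(C)C)(C(C)C)C(C)C)CC[C@@H]1C(=O)N2[C@H](Cc3ccccc3)COC2=O
F11 | step 3 | (R)-4-benzyl-3-{(1S,2R)-2-[(2E)-but-2-en-2-yl]-3-methyl-4-oxocyclohexane-1-carbonyl}oxazolidin-2-one | C/C=C(\C)[C@@H]1C(C)C(=O)CC[C@@H]1C(=O)N2[C@H](Cc3ccccc3)COC2=O
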